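**Plan**
1. The last disconnections are the catechol silyl ethers and the pyran C=C, which goes back to a chromanone C=O; an oxygen is then restored at C3 of the cyclobuta[a]indene core.
2. Both cyclobutane bonds, C7b–C2a and C1–C2, are cut together. C7b=C1 becomes an E-stilbene alkene and C2a=C2 a dimethylallyl alkene; they are held apart only by C3 and two neighbouring ring A carbons, a 1,6-diene set up for five-ring-then-four-ring closure.
3. The diene is cut at ring A–C7b (aryl triflate plus styrylboronate) and at C3–C2a (aryl aldehyde plus 2-methylpropenylzinc). Ring A with its pyranone goes back to phloroglucinol and 3-methylbut-2-enoic acid.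
4. Forward: pyranone ring, O-methylation, formylation, triflation, Suzuki coupling, alkenylation; one photochemical step then closes the cyclopentane and the cyclobutane; the pyran double bond is made last.
5. Stereochemistry: a ligand-controlled alkenylzinc addition sets an (S) carbinol at C3. Allylic strain around it dictates C2a and C7b, the ring fusion is forced cis, the C1 aryl goes exo, and the C3 oxygen is then removed.

Key step: step 10

Remark: the carbocyclic core is numbered as cyclobuta[a]indene (C1 aryl-bearing CH, C2 CMe2, C2a and C7b ring-fusion CH, C3 next to ring A, ring A = C3a–C7a); the early bicyclic intermediates are numbered as chromans. The target is then (1S,2aS,7bR). The chromanone carbonyl is carried unprotected, because the zinc reagent of step 8 does not add to it and a ketal would be reduced in step 11. TBS = tert-butyldimethylsilyl.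

**Step 1**
Reactants: 1 phloroglucinol; 2 3-methylbut-2-enoic acid
Product: 3 5,7-dihydroxy-2,2-dimethylchroman-4-one
Conditions: P2O5, MeSO3H, 70 °C
Reagents that add atoms: none
Why: Friedel–Crafts acylation of the symmetrical triphenol by the activated acid, followed by oxa-Michael closure of the ortho hydroxyl onto the β,β-dimethyl enone, should give the 2,2-dimethylchromanone with no regiochemical choice.

**Step 2**
Reactants: 3 5,7-dihydroxy-2,2-dimethylchroman-4-one
Product: 4 5-hydroxy-7-methoxy-2,2-dimethylchroman-4-one
Conditions: MeI (1.1 equiv), K2CO3 (1.1 equiv), acetone, 40 °C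
Reagents that add atoms: iodomethane, CI
Why: Williamson etherification should take place only at the 7-hydroxyl, because the 5-hydroxyl is locked in a hydrogen bond to the carbonyl and is far less nucleophilic with one equivalent of base.

**Step 3**
Reactants: 4 5-hydroxy-7-methoxy-2,2-dimethylchroman-4-one
Product: 5 5-hydroxy-7-methoxy-2,2-dimethyl-4-oxochromane-6-carbaldehyde
Conditions: MgCl2 (2 equiv), Et3N (4 equiv), (CH2O)n (6 equiv), MeCN, 80 °C; then 1 M HCl
Reagents that add atoms: paraformaldehyde (as formaldehyde), C=O
Why: In the magnesium-mediated ortho-formylation (Casnati–Skattebøl) formaldehyde is delivered inside the magnesium phenoxide only to the carbon ortho to the free hydroxyl, here C6 and not C8, and the hydroxymethyl intermediate is oxidised by a second formaldehyde through hydride transfer.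

**Step 4**
Reactants: 5 5-hydroxy-7-methoxy-2,2-dimethyl-4-oxochromane-6-carbaldehyde
Product: 6 6-formyl-7-methoxy-2,2-dimethyl-4-oxochroman-5-yl trifluoromethanesulfonate
Conditions: Tf2O (1.3 equiv), pyridine (3 equiv), CH2Cl2, −10 to 20 °C
Reagents that add atoms: trifluoromethanesulfonic anhydride, O=S(=O)(OS(=O)(=O)C(F)(F)F)C(F)(F)F
Why: O-sulfonylation of the acidic, doubly hydrogen-bonded phenol is the standard route to aryl triflates and leaves the ketone and the aldehyde untouched.

**Step 5**
Reactants: 7 3,4-dihydroxybenzaldehyde
Product: 8 3,4-bis(tert-butyldimethylsilyloxy)benzaldehyde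
Conditions: TBSCl (2.4 equiv), imidazole (5 equiv), DMF, 20 °C
Reagents that add atoms: tert-butylchlorodimethylsilane, CC(C)(C)[Si](C)(C)Cl
Why: Imidazole-promoted silylation masks the catechol as ethers that should survive base, organozinc, light and dilute acid, and that fluoride removes at the end without acid, which the electron-rich chromene would not tolerate.

**Step 6**
Reactants: 8 3,4-bis(tert-butyldimethylsilyloxy)benzaldehyde
Product: 9 (E)-2-[3,4-bis(tert-butyldimethylsilyloxy)styryl]-4,4,5,5-tetramethyl-1,3,2-dioxaborolane
Conditions: CH2(Bpin)2 (1.2 equiv), lithium 2,2,6,6-tetramethylpiperidide (1.2 equiv, from the amine and n-BuLi), THF, 0 °C; then 8, −78 to 20 °C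
Reagents that add atoms: bis(4,4,5,5-tetramethyl-1,3,2-dioxaborolan-2-yl)methane, CC1(C)OB(CB2OC(C)(C)C(C)(C)O2)OC1(C)C
Why: In the boron–Wittig olefination the lithiated geminal bis(boronate) adds to the aldehyde and syn B–O elimination should give the alkenylboronate with the E geometry usual for aryl aldehydes.

**Step 7**
Reactants: 6 6-formyl-7-methoxy-2,2-dimethyl-4-oxochroman-5-yl trifluoromethanesulfonate; 9 (E)-2-[3,4-bis(tert-butyldimethylsilyloxy)styryl]-4,4,5,5-tetramethyl-1,3,2-dioxaborolane
Product: 10 5-[(E)-3,4-bis(tert-butyldimethylsilyloxy)styryl]-7-methoxy-2,2-dimethyl-4-oxochromane-6-carbaldehyde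
Conditions: Pd(OAc)2 (5 mol %), 2-dicyclohexylphosphino-2',6'-dimethoxybiphenyl (SPhos, 10 mol %), K3PO4 (3 equiv), toluene/H2O 10:1, 60 °C
Reagents that add atoms: none
Why: In this Suzuki–Miyaura coupling the electron-poor triflate should add readily to zerovalent palladium, the bulky biarylphosphine copes with the two ortho substituents, the alkene geometry of the boronate is retained, and the mild phosphate base spares the aryl silyl ethers.

**Step 8**
Reactants: 10 5-[(E)-3,4-bis(tert-butyldimethylsilyloxy)styryl]-7-methoxy-2,2-dimethyl-4-oxochromane-6-carbaldehyde; 11 1-bromo-2-methylprop-1-ene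
Product: 14 5-[(E)-3,4-bis(tert-butyldimethylsilyloxy)styryl]-6-[(1S)-1-hydroxy-3-methylbut-2-enyl]-7-methoxy-2,2-dimethylchroman-4-one, via 2-methylprop-1-enyllithium 12 (not isolated), via bis(2-methylprop-1-enyl)zinc 13 (not isolated)
Conditions: 11 (2.4 equiv), t-BuLi (4.8 equiv), Et2O, −78 °C; ZnBr2 (1.2 equiv), −78 to 0 °C; N,N,N',N'-tetraethylethylenediamine (2 equiv), (2S)-(−)-3-exo-(morpholino)isoborneol [(−)-MIB, 10 mol %], toluene; then 10, 0 °C; aq NH4Cl
Reagents that add atoms: none
Why: In this amino alcohol-catalysed enantioselective addition of an alkenylzinc to an aryl aldehyde the zinc reagent leaves the chromanone ketone alone, the diamine ties up LiBr so that the racemic background path is suppressed, and the (−)-MIB zinc alkoxide should deliver the 2-methylpropenyl group to the Si face of the formyl group, which corresponds to the (S) carbinol.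

**Step 9**
Reactants: 14 5-[(E)-3,4-bis(tert-butyldimethylsilyloxy)styryl]-6-[(1S)-1-hydroxy-3-methylbut-2-enyl]-7-methoxy-2,2-dimethylchroman-4-one
Product: 15 5-[(E)-3,4-bis(tert-butyldimethylsilyloxy)styryl]-6-[(1S)-1-(tert-butyldimethylsilyloxy)-3-methylbut-2-enyl]-7-methoxy-2,2-dimethylchroman-4-one
Conditions: TBSCl (1.5 equiv), imidazole (3 equiv), DMAP (cat.), DMF, 20 °C
Reagents that add atoms: tert-butylchlorodimethylsilane, CC(C)(C)[Si](C)(C)Cl
Why: Base-mediated silylation under non-acidic conditions protects the easily ionised benzylic, allylic carbinol without touching its configuration and enlarges the group that has to stay out of the alkene plane in step 10.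

**Step 10**
Reactants: 15 5-[(E)-3,4-bis(tert-butyldimethylsilyloxy)styryl]-6-[(1S)-1-(tert-butyldimethylsilyloxy)-3-methylbut-2-enyl]-7-methoxy-2,2-dimethylchroman-4-one
Product: 16 (1S,2aS,3S,7bS)-cyclobuta[a]indene cycloadduct: C1 3,4-bis(tert-butyldimethylsilyloxy)phenyl (exo), C2 gem-dimethyl, C3 tert-butyldimethylsilyloxy (exo, trans to the cyclobutane), 4-methoxy, and a 2,2-dimethyl-2,3-dihydropyran-4-one fused at C6 (O) and C7 (C=O)
Conditions: thioxanthone (10 mol %), degassed PhCF3 (0.01 M), 405 nm LEDs, 20 °C, argon
Reagents that add atoms: none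
Why: Thioxanthone (triplet energy about 65 kcal/mol) absorbs the 405 nm light and passes its triplet energy to the stilbene, the lowest triplet of 15, which relaxes to a twisted 1,2-diradical; this is the sensitised intramolecular styrene–alkene [2+2] photocycloaddition across a three-atom tether, the known route to bicyclo[3.2.0]heptanes. The cyclopentane closes first by 5-exo attack of the C7b radical on C2a, the less substituted carbon of the dimethylallyl alkene (rule of five), leaving a benzylic radical at C1 and a tertiary radical at C2; after intersystem crossing these combine to close the cyclobutane, so the CMe2 carbon comes straight from the side chain. C2a and C7b are set by the C3 carbinol centre: A(1,3) strain with the Z-methyl keeps the C3–H bond in the alkene plane, ring A and the silyloxy group then lie on opposite faces, and C7b, which can only arrive from the ring A side, bonds anti to the silyloxy group, which gives the (2aS,7bS) adduct with that group exo. The ring fusion must be cis because a trans-fused 1,4-diradical cannot close and cleaves back to the diene, and the aryl group at C1 should end exo, trans to ring A, in the less hindered closure that also matches the E geometry. The step needs chemoselectivity for the stilbene over the chromanone and 5-exo over 6-endo regioselectivity: the first is secured because only the stilbene triplet lies below that of the sensitiser (E/Z isomerisation merely returns material to the same diradical), the second by the three-atom link of C3 and two ring A carbons between C7b and C2a.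

**Step 11**
Reactants: 16 the (1S,2aS,3S,7bS) cycloadduct
Product: 17 (1S,2aS,7bR)-C3-methylene chromanone: as 16 but with CH2 at C3
Conditions: Et3SiH (5 equiv), CF3CO2H (3 equiv), CH2Cl2, −40 to 0 °C
Reagents that add atoms: none
Why: In this ionic hydrogenation the acid ionises the benzylic silyl ether to a cation stabilised by the ortho methoxy and para pyran oxygen, which Et3SiH should trap faster than the cyclobutane can open, while the vinylogous-ester chromanone and the aryl silyl ethers do not react under such mild acid and no stereocentre is involved.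

**Step 12**
Reactants: 17 the (1S,2aS,7bR) C3-methylene chromanone
Product: 18 the corresponding pyran-4-ol (chromanol), mixture of epimers at the new carbinol carbon
Conditions: NaBH4 (2 equiv), CeCl3·7H2O (1.2 equiv), MeOH/THF 1:1, 0 °C
Reagents that add atoms: none
Why: Luche reduction activates the deactivated aryl ketone with the cerium salt and stays non-basic enough to keep the aryl silyl ethers; the new carbinol centre is lost in the next step, so its configuration does not matter.

**Step 13**
Reactants: 18 the chromanol
Product: 19 bis(tert-butyldimethylsilyl) ether of the target (2,2-dimethyl-2H-chromene)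
Conditions: p-TsOH·H2O (5 mol %), toluene (0.02 M), 50 °C
Reagents that add atoms: none
Why: Acid-catalysed E1 dehydration proceeds through a benzylic cation stabilised by the para methoxy and ortho pyran oxygen and can only lose the adjacent CH2 proton, giving the 2H-chromene; low acid loading and dilution should hold back dimerisation.

**Step 14**
Reactants: 19 bis(tert-butyldimethylsilyl) ether of the target
Product: 20 target, (1S,2aS,7bR)-1-(3,4-dihydroxyphenyl)-4-methoxy-2,2-dimethyl-2,2a,3,7b-tetrahydro-1H-cyclobuta[a]indene with a 2,2-dimethyl-2H-pyran fused at C6 (O) and C7 (CH=)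
Conditions: Bu4NF (2.5 equiv), AcOH (2.5 equiv), THF, 0 °C, argon
Reagents that add atoms: none
Why: Fluoride cleaves the aryl Si–O bonds, and the acetic acid buffer keeps the liberated catechol protonated and so protected from air oxidation, under conditions that touch neither the chromene nor the cyclobutane.

**Compound list**
1 | phloroglucinol | Oc1cc(O)cc(O)c1 | starting material
2 | 3-methylbut-2-enoic acid | CC(C)=CC(O)=O | starting material
3 | 5,7-dihydroxy-2,2-dimethylchroman-4-one | CC1(C)CC(=O)c2c(O)cc(O)cc2O1 | intermediate
4 | 5-hydroxy-7-methoxy-2,2-dimethylchroman-4-one | COc1cc(O)c2C(=O)CC(C)(C)Oc2c1 | intermediate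
5 | 5-hydroxy-7-methoxy-2,2-dimethyl-4-oxochromane-6-carbaldehyde | COc1cc2OC(C)(C)CC(=O)c2c(O)c1C=O | intermediate
6 | 6-formyl-7-methoxy-2,2-dimethyl-4-oxochroman-5-yl trifluoromethanesulfonate | COc1cc2OC(C)(C)CC(=O)c2c(OS(=O)(=O)C(F)(F)F)c1C=O | intermediate
7 | 3,4-dihydroxybenzaldehyde | O=Cc1ccc(O)c(O)c1 | starting material
8 | 3,4-bis(tert-butyldimethylsilyloxy)benzaldehyde | O=Cc1ccc(O[Si](C)(C)C(C)(C)C)c(O[Si](C)(C)C(C)(C)C)c1 | intermediate
9 | (E)-2-[3,4-bis(tert-butyldimethylsilyloxy)styryl]-4,4,5,5-tetramethyl-1,3,2-dioxaborolane | CC1(C)OB(/C=C/c2ccc(O[Si](C)(C)C(C)(C)C)c(O[Si](C)(C)C(C)(C)C)c2)OC1(C)C | intermediate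
10 | 5-[(E)-3,4-bis(tert-butyldimethylsilyloxy)styryl]-7-methoxy-2,2-dimethyl-4-oxochromane-6-carbaldehyde | COc1cc2OC(C)(C)CC(=O)c2c(/C=C/c2ccc(O[Si](C)(C)C(C)(C)C)c(O[Si](C)(C)C(C)(C)C)c2)c1C=O | intermediate
11 | 1-bromo-2-methylprop-1-ene | CC(C)=CBr | starting material
12 | 2-methylprop-1-enyllithium | [Li]C=C(C)C | intermediate
13 | bis(2-methylprop-1-enyl)zinc | CC(C)=C[Zn]C=C(C)C | intermediate
14 | 5-[(E)-3,4-bis(tert-butyldimethylsilyloxy)styryl]-6-[(1S)-1-hydroxy-3-methylbut-2-enyl]-7-methoxy-2,2-dimethylchroman-4-one | COc1cc2OC(C)(C)CC(=O)c2c(/C=C/c2ccc(O[Si](C)(C)C(C)(C)C)c(O[Si](C)(C)C(C)(C)C)c2)c1[C@@H](O)C=C(C)C | intermediate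
15 | 5-[(E)-3,4-bis(tert-butyldimethylsilyloxy)styryl]-6-[(1S)-1-(tert-butyldimethylsilyloxy)-3-methylbut-2-enyl]-7-methoxy-2,2-dimethylchroman-4-one | COc1cc2OC(C)(C)CC(=O)c2c(/C=C/c2ccc(O[Si](C)(C)C(C)(C)C)c(O[Si](C)(C)C(C)(C)C)c2)c1[C@@H](O[Si](C)(C)C(C)(C)C)C=C(C)C | intermediate
16 | (1S,2aS,3S,7bS) cycloadduct, C3 silyloxy exo, C1 aryl exo, pyran-4-one intact | COc1cc2c(c3c1[C@@H](O[Si](C)(C)C(C)(C)C)[C@H]1[C@@H]3[C@H](c3ccc(O[Si](C)(C)C(C)(C)C)c(O[Si](C)(C)C(C)(C)C)c3)C1(C)C)C(=O)CC(C)(C)O2 | intermediate
17 | (1S,2aS,7bR) C3-methylene chromanone | COc1cc2c(c3c1C[C@H]1[C@@H]3[C@H](c3ccc(O[Si](C)(C)C(C)(C)C)c(O[Si](C)(C)C(C)(C)C)c3)C1(C)C)C(=O)CC(C)(C)O2 | intermediate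
18 | chromanol from 17, both carbinol epimers | COc1cc2c(c3c1C[C@H]1[C@@H]3[C@H](c3ccc(O[Si](C)(C)C(C)(C)C)c(O[Si](C)(C)C(C)(C)C)c3)C1(C)C)C(O)CC(C)(C)O2 | intermediate
19 | bis(tert-butyldimethylsilyl) ether of the target | COc1cc2c(c3c1C[C@H]1[C@@H]3[C@H](c3ccc(O[Si](C)(C)C(C)(C)C)c(O[Si](C)(C)C(C)(C)C)c3)C1(C)C)C=CC(C)(C)O2 | intermediate
20 | CNP0207533.1, (1S,2aS,7bR) | COc1cc2c(c3c1C[C@H]1[C@@H]3[C@H](c3ccc(O)c(O)c3)C1(C)C)C=CC(C)(C)O2 | target

**Step count**
Total: 14 steps. Longest linear sequence: 12 steps (steps 1–4 and 7–14, from phloroglucinol); steps 5 and 6 make boronate 9 on a side branch.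

**Steps most likely to fail**

Step 10. The congested stilbene triplet may decay by E/Z cycling faster than it bonds, the 1,4-diradical may disproportionate (hydrogen transfer from a C2 methyl to C1) instead of closing, or the facial bias may be incomplete. The fallback sets out from 15 and comes back at 16, replacing energy transfer by hole catalysis. With [Ru(bpz)3](PF6)2 (2 mol %), air, MeNO2 and blue LEDs the electron-rich stilbene is oxidised to its radical cation, which should add to C2a in the same 5-exo sense and close the four-membered ring before back electron transfer, as in radical-cation [2+2] cycloadditions of electron-rich styrenes. The same allylic-strain model applies, and no new compound arises (F0).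

Step 11. The C3 cation is a cyclobutylcarbinyl cation, so cleavage of the C2a–C2 bond with opening of the four-membered ring may compete with hydride capture, and longer acid exposure may begin to reduce the chromanone. The fallback sets out from 14 and comes back at 17, using a radical instead of a cation. The silylation is omitted and 14 is irradiated under the conditions of step 10 to give the C3-hydroxy cycloadduct F1. PhOC(S)Cl, pyridine and DMAP in CH2Cl2 then give the O-phenyl thionocarbonate F2. Bu3SnH with AIBN in toluene at 80 °C (Barton–McCombie deoxygenation) should give 17, because a benzylic C3 radical does not open the cyclobutane at a competitive rate and tin hydride leaves the ketone alone.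

Step 8. Enantioselectivity may be insufficient on the di-ortho-substituted aldehyde, or lithium salts may drive racemic background addition. The fallback sets out from 10 and comes back at 14, setting the centre by reduction instead of addition. Addition of 13 in the presence of achiral 2-(dimethylamino)ethanol gives the racemic carbinol F3. MnO2 in CH2Cl2 oxidises it to the aryl 2-methylpropenyl ketone F4. Corey–Bakshi–Shibata reduction with (R)-2-methyl-CBS-oxazaborolidine and catecholborane in toluene at −78 °C should return (S)-14, on the assumption that the twisted ring A acts as the large group and that the much less electrophilic chromanone does not react.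

**Further compounds**
F0 | step 10 | none | none
F1 | step 11 | (1S,2aS,3S,7bS) C3-hydroxy cycloadduct | COc1cc2c(c3c1[C@@H](O)[C@H]1[C@@H]3[C@H](c3ccc(O[Si](C)(C)C(C)(C)C)c(O[Si](C)(C)C(C)(C)C)c3)C1(C)C)C(=O)CC(C)(C)O2
F2 | step 11 | O-phenyl thionocarbonate of F1 | COc1cc2c(c3c1[C@@H](OC(=S)Oc4ccccc4)[C@H]1[C@@H]3[C@H](c3ccc(O[Si](C)(C)C(C)(C)C)c(O[Si](C)(C)C(C)(C)C)c3)C1(C)C)C(=O)CC(C)(C)O2
F3 | step 8 | racemic carbinol corresponding to 14 | COc1cc2OC(C)(C)CC(=O)c2c(/C=C/c2ccc(O[Si](C)(C)C(C)(C)C)c(O[Si](C)(C)C(C)(C)C)c2)c1C(O)C=C(C)C
F4 | step 8 | 5-[(E)-3,4-bis(tert-butyldimethylsilyloxy)styryl]-7-methoxy-2,2-dimethyl-6-(3-methylbut-2-enoyl)chroman-4-one | COc1cc2OC(C)(C)CC(=O)c2c(/C=C/c2ccc(O[Si](C)(C)C(C)(C)C)c(O[Si](C)(C)C(C)(C)C)c2)c1C(=O)C=C(C)C
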